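## Retrosynthetic overview

1. The enone carbonyl comes last, by oxidation of a ring allylic alcohol. That alcohol first serves to direct a 1,3-syn reduction that sets the lactone carbinol and lets the γ-lactone close.
2. The side chain is attached as an alkenyl ketone: a neopentyl aldehyde plus an (E)-vinyl iodide (Nozaki–Hiyama–Kishi coupling, then oxidation).
3. The cyclohexene, its quaternary carbon and both ring oxygens (already differentiated as OAc and OSi) come from one catalytic enantioselective Diels–Alder reaction between an α-substituted acrolein and an (E,E)-1-acetoxy-4-silyloxybutadiene.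
4. Fragments: the acrolein from methyl 4-oxobutanoate and formaldehyde; the diene from (E,E)-1,4-diacetoxybutadiene; the vinyl iodide from pent-1-en-4-yne (carboalumination/iodination) and 2-methylbut-3-en-2-ol (cross-metathesis).
5. Ring order: carbocycle first (Diels–Alder), spiro-γ-lactone second (reduction/lactonisation).

Assumption: compounds 1, 3, 7 and 10 are taken as commercially available (all achiral); atom labels such as C1, C5, C6, C9 in the text follow the 2-oxaspiro[4.5]decane numbering of the target.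

## Route

Step 1
Reactants: 1 methyl 4-oxobutanoate
Product: 2 methyl 3-formylbut-3-enoate
Conditions: 37% aq. CH2O, pyrrolidine (10 mol%), propionic acid (10 mol%), i-PrOH, 45 °C
Reagents that add atoms: formaldehyde C=O
Why: Organocatalytic Mannich-type α-methylenation (enamine addition to formaldehyde, then amine-assisted dehydration) turns the enolisable aldehyde into the α-substituted acrolein without touching the ester; no stereocentre is formed.

Step 2
Reactants: 3 (1E,3E)-buta-1,3-diene-1,4-diyl diacetate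
Product: 5 (1E,3E)-4-[(tert-butyldimethylsilyl)oxy]buta-1,3-dien-1-yl acetate, via lithium dienolate 4 (not isolated)
Conditions: MeLi (2.0 equiv), THF, −78 °C; then TBSCl (2.2 equiv), HMPA, −78 → 0 °C
Reagents that add atoms: tert-butyldimethylsilyl chloride CC(C)(C)[Si](C)(C)Cl
Why: House-type enol-acetate cleavage by MeLi gives the geometry-retaining lithium dienolate (the anionic mono-enolate resists a second attack), and O-silylation leaves an (E,E)-diene whose two oxygen termini differ in donor strength and in later deprotection chemistry.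

Step 3
Reactants: 2 methyl 3-formylbut-3-enoate; 5 (1E,3E)-4-[(tert-butyldimethylsilyl)oxy]buta-1,3-dien-1-yl acetate
Product: 6 methyl 2-[(1S,2S,5S)-5-acetoxy-2-[(tert-butyldimethylsilyl)oxy]-1-formylcyclohex-3-en-1-yl]acetate
Conditions: (R)-o-tolyl-CBS oxazaborolidine (20 mol%), Tf2NH (16 mol%), CH2Cl2, −78 °C
Reagents that add atoms: none
Why: Proposed new method: the metal-free cationic oxazaborolidine binds the formyl oxygen of 2 (B–O coordination plus formyl C–H···O contact) and shields one face of the s-trans enal, so 5 adds endo to the Re face of the α-carbon (the mirror image of the sense derived from the formyl C–H···O binding model for the (S)-catalyst with 2-substituted acroleins); in the asynchronous transition state the stronger silyloxy donor places its own terminus on the α-carbon and the acetoxy terminus on the CH2, which sets the quaternary carbon and the two cis ring C–O centres in one step; the closest known reaction is the oxazaborolidinium-catalysed Diels–Alder addition of 2-methyl- and 2-bromoacrolein to simple dienes, not yet shown for a 1-acyloxy-4-silyloxy diene or for regiocontrol by such a donor hierarchy.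

Step 4
Reactants: 7 pent-1-en-4-yne
Product: 9 (1E)-1-iodo-2-methylpenta-1,4-diene, via alkenyldimethylalane 8 (not isolated)
Conditions: Me3Al (2.0 equiv), Cp2ZrCl2 (20 mol%), CH2Cl2, 0 °C → rt; then I2, THF, −30 → 0 °C
Reagents that add atoms: trimethylaluminium C[Al](C)C; iodine II
Why: Negishi Zr-catalysed syn-carboalumination of the terminal alkyne (methyl to the internal carbon) followed by iodinolysis with retention gives the (E)-trisubstituted vinyl iodide, the isolated terminal alkene being far less reactive.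

Step 5
Reactants: 9 (1E)-1-iodo-2-methylpenta-1,4-diene; 10 2-methylbut-3-en-2-ol
Product: 11 (3E,6E)-7-iodo-2,6-dimethylhepta-3,6-dien-2-ol
Conditions: 10 (5 equiv), Hoveyda–Grubbs II (5 mol%), 1,4-benzoquinone (10 mol%), CH2Cl2, 40 °C
Reagents that add atoms: none
Why: Olefin cross-metathesis of the terminal alkene with an excess of the slowly dimerising tertiary allylic alcohol gives the E-disubstituted alkene, while the trisubstituted vinyl iodide does not take part and benzoquinone suppresses isomerisation of the skipped diene.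

Step 6
Reactants: 6 methyl 2-[(1S,2S,5S)-5-acetoxy-2-[(tert-butyldimethylsilyl)oxy]-1-formylcyclohex-3-en-1-yl]acetate; 11 (3E,6E)-7-iodo-2,6-dimethylhepta-3,6-dien-2-ol
Product: 13 methyl 2-[(1R,2S,5S)-5-acetoxy-2-[(tert-butyldimethylsilyl)oxy]-1-[(2E,5E)-1,7-dihydroxy-3,7-dimethylocta-2,5-dien-1-yl]cyclohex-3-en-1-yl]acetate (both carbinol epimers), via alkenylchromium(III) dichloride 12 (not isolated)
Conditions: 11 (1.5 equiv), CrCl2 (4 equiv), NiCl2 (2 mol%), DMSO, rt; short silica plug, used at once
Reagents that add atoms: none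
Why: In this Nozaki–Hiyama–Kishi coupling the Ni-generated alkenylchromium reagent adds chemoselectively to the neopentyl aldehyde with retention of alkene geometry in the presence of ester, acetate, silyl ether and free tertiary OH, and the carbinol configuration is irrelevant because step 7 erases it.

Step 7
Reactants: 13 methyl 2-[(1R,2S,5S)-5-acetoxy-2-[(tert-butyldimethylsilyl)oxy]-1-[(2E,5E)-1,7-dihydroxy-3,7-dimethylocta-2,5-dien-1-yl]cyclohex-3-en-1-yl]acetate
Product: 14 methyl 2-[(1S,2S,5S)-5-acetoxy-2-[(tert-butyldimethylsilyl)oxy]-1-[(2E,5E)-7-hydroxy-3,7-dimethylocta-2,5-dienoyl]cyclohex-3-en-1-yl]acetate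
Conditions: Dess–Martin periodinane, NaHCO3, CH2Cl2, 0 °C → rt
Reagents that add atoms: none
Why: Dess–Martin oxidation of the secondary allylic alcohol gives the enone (the tertiary alcohol is inert), removing the uncontrolled carbinol centre and forestalling premature lactonisation.

Step 8
Reactants: 14 methyl 2-[(1S,2S,5S)-5-acetoxy-2-[(tert-butyldimethylsilyl)oxy]-1-[(2E,5E)-7-hydroxy-3,7-dimethylocta-2,5-dienoyl]cyclohex-3-en-1-yl]acetate
Product: 15 methyl 2-[(1S,2S,5S)-5-acetoxy-2-hydroxy-1-[(2E,5E)-7-hydroxy-3,7-dimethylocta-2,5-dienoyl]cyclohex-3-en-1-yl]acetate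
Conditions: HF·pyridine, pyridine, THF, 0 °C → rt
Reagents that add atoms: none
Why: Buffered, weakly acidic fluoride desilylation frees the ring hydroxyl without retro-aldol cleavage of the β-hydroxy ketone or acetate migration.

Step 9
Reactants: 15 methyl 2-[(1S,2S,5S)-5-acetoxy-2-hydroxy-1-[(2E,5E)-7-hydroxy-3,7-dimethylocta-2,5-dienoyl]cyclohex-3-en-1-yl]acetate
Product: 17 (1R,5S,6S,9S)-6-hydroxy-1-[(1E,4E)-6-hydroxy-2,6-dimethylhepta-1,4-dien-1-yl]-3-oxo-2-oxaspiro[4.5]dec-7-en-9-yl acetate, via syn-diol ester 16 (not isolated)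
Conditions: Et2BOMe (1.2 equiv), THF/MeOH 4:1, −78 °C; NaBH4, −78 °C; AcOH, MeOH co-evaporation; then PPTS (cat.), CH2Cl2, rt
Reagents that add atoms: none
Why: In this Narasaka–Prasad reduction the diethylboron chelate of the β-hydroxy ketone (ring carbinol substituent equatorial) is attacked axially by external hydride to give the 1,3-syn diol, i.e. the (R)-carbinol with the side chain on the C6 side, and the new hydroxyl then closes the spiro-γ-lactone on the methyl ester (lactonisation), the ring hydroxyl being trans to the ester arm and poorly placed to compete.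

Step 10
Reactants: 17 (1R,5S,6S,9S)-6-hydroxy-1-[(1E,4E)-6-hydroxy-2,6-dimethylhepta-1,4-dien-1-yl]-3-oxo-2-oxaspiro[4.5]dec-7-en-9-yl acetate
Product: 18 (+)-miliusane XVII
Conditions: Dess–Martin periodinane, NaHCO3, CH2Cl2, 0 °C → rt
Reagents that add atoms: none
Why: Dess–Martin oxidation of the one remaining secondary (allylic) alcohol gives the cyclohexenone, while the tertiary alcohol, lactone and acetate are inert and no stereocentre is touched.

## Compound list

1 | methyl 4-oxobutanoate | COC(=O)CCC=O | starting material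
2 | methyl 3-formylbut-3-enoate | COC(=O)CC(=C)C=O | intermediate
3 | (1E,3E)-buta-1,3-diene-1,4-diyl diacetate | CC(=O)O/C=C/C=C/OC(C)=O | starting material
4 | lithium (1E,3E)-4-acetoxybuta-1,3-dien-1-olate | CC(=O)O/C=C/C=C/[O-].[Li+] | intermediate
5 | (1E,3E)-4-[(tert-butyldimethylsilyl)oxy]buta-1,3-dien-1-yl acetate | CC(=O)O/C=C/C=C/O[Si](C)(C)C(C)(C)C | intermediate
6 | methyl 2-[(1S,2S,5S)-5-acetoxy-2-[(tert-butyldimethylsilyl)oxy]-1-formylcyclohex-3-en-1-yl]acetate (CHO, OTBS and OAc all cis) | CC(=O)O[C@@H]1C=C[C@H](O[Si](C)(C)C(C)(C)C)[C@@](C=O)(CC(=O)OC)C1 | intermediate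
7 | pent-1-en-4-yne | C#CCC=C | starting material
8 | dimethyl[(1E)-2-methylpenta-1,4-dien-1-yl]alane | C[Al](C)/C=C(\C)CC=C | intermediate
9 | (1E)-1-iodo-2-methylpenta-1,4-diene | I/C=C(\C)CC=C | intermediate
10 | 2-methylbut-3-en-2-ol | C=CC(C)(C)O | starting material
11 | (3E,6E)-7-iodo-2,6-dimethylhepta-3,6-dien-2-ol | I/C=C(\C)C/C=C/C(C)(C)O | intermediate
12 | dichloro[(1E,4E)-6-hydroxy-2,6-dimethylhepta-1,4-dien-1-yl]chromium(III) | Cl[Cr](Cl)/C=C(\C)C/C=C/C(C)(C)O | intermediate
13 | methyl 2-[(1R,2S,5S)-5-acetoxy-2-[(tert-butyldimethylsilyl)oxy]-1-[(2E,5E)-1,7-dihydroxy-3,7-dimethylocta-2,5-dien-1-yl]cyclohex-3-en-1-yl]acetate (both carbinol epimers; ring geometry as in 6) | CC(=O)O[C@@H]1C=C[C@H](O[Si](C)(C)C(C)(C)C)[C@@](C(O)/C=C(\C)C/C=C/C(C)(C)O)(CC(=O)OC)C1 | intermediate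
14 | methyl 2-[(1S,2S,5S)-5-acetoxy-2-[(tert-butyldimethylsilyl)oxy]-1-[(2E,5E)-7-hydroxy-3,7-dimethylocta-2,5-dienoyl]cyclohex-3-en-1-yl]acetate | CC(=O)O[C@@H]1C=C[C@H](O[Si](C)(C)C(C)(C)C)[C@@](C(=O)/C=C(\C)C/C=C/C(C)(C)O)(CC(=O)OC)C1 | intermediate
15 | methyl 2-[(1S,2S,5S)-5-acetoxy-2-hydroxy-1-[(2E,5E)-7-hydroxy-3,7-dimethylocta-2,5-dienoyl]cyclohex-3-en-1-yl]acetate | CC(=O)O[C@@H]1C=C[C@H](O)[C@@](C(=O)/C=C(\C)C/C=C/C(C)(C)O)(CC(=O)OC)C1 | intermediate
16 | methyl 2-[(1S,2S,5S)-5-acetoxy-1-[(1R,2E,5E)-1,7-dihydroxy-3,7-dimethylocta-2,5-dien-1-yl]-2-hydroxycyclohex-3-en-1-yl]acetate | CC(=O)O[C@@H]1C=C[C@H](O)[C@@]([C@H](O)/C=C(\C)C/C=C/C(C)(C)O)(CC(=O)OC)C1 | intermediate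
17 | (1R,5S,6S,9S)-6-hydroxy-1-[(1E,4E)-6-hydroxy-2,6-dimethylhepta-1,4-dien-1-yl]-3-oxo-2-oxaspiro[4.5]dec-7-en-9-yl acetate | CC(=O)O[C@@H]1C=C[C@H](O)[C@@]2(CC(=O)O[C@@H]2/C=C(\C)C/C=C/C(C)(C)O)C1 | intermediate
18 | (+)-miliusane XVII, (1R,5R,9S)-1-[(1E,4E)-6-hydroxy-2,6-dimethylhepta-1,4-dien-1-yl]-3,6-dioxo-2-oxaspiro[4.5]dec-7-en-9-yl acetate | CC(=O)O[C@@H]1C=CC(=O)[C@@]2(CC(=O)O[C@@H]2/C=C(\C)C/C=C/C(C)(C)O)C1 | target

## Step count and risks

Total steps: 10. Longest linear sequence: 7 (steps 1, 3, 6, 7, 8, 9, 10).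

The three steps most likely to fail:

Step 3, the new Diels–Alder reaction. It may give a regioisomer mixture if the acetoxy terminus competes as director, hetero-Diels–Alder or Mukaiyama-type attack at the formyl group, or the wrong or a weak facial bias. The facial sense rests on a binding model, not on a measured result for this substrate; if 6 proves to be the antipode, the (S)-catalyst is used instead. The fallback uses only known chemistry and sets out from 2 and 5. An uncatalysed thermal Diels–Alder reaction (toluene, 70 °C, BHT), endo- and regioselective by the same orbital bias, gives the racemate, that is 6 together with its mirror image methyl 2-[(1R,2R,5R)-5-acetoxy-2-[(tert-butyldimethylsilyl)oxy]-1-formylcyclohex-3-en-1-yl]acetate F1. A lipase (Amano PS, pH 7 buffer/MTBE, 30 °C) then hydrolyses the allylic acetate of one antipode; taking the ring CH2 next to the quaternary carbon as the large group, Kazlauskas' rule predicts the (5S)-acetate. This gives methyl 2-[(1S,2S,5S)-2-[(tert-butyldimethylsilyl)oxy]-1-formyl-5-hydroxycyclohex-3-en-1-yl]acetate F2 and leaves F1 untouched. After chromatographic separation, Ac2O/pyridine/DMAP re-acetylates F2 and the route is rejoined at 6.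

Step 6, the Nozaki–Hiyama–Kishi coupling. The aldehyde is neopentylic and may react slowly, and the γ-hydroxy ester 13 may lactonise before it can be oxidised. The fallback replaces carbonyl addition by acylation and sets out from 6 and 11. Pinnick oxidation (NaClO2, NaH2PO4, 2-methylbut-2-ene, t-BuOH/H2O) gives (1S,2S,5S)-5-acetoxy-2-[(tert-butyldimethylsilyl)oxy]-1-(2-methoxy-2-oxoethyl)cyclohex-3-ene-1-carboxylic acid F3. Ghosez's reagent (1-chloro-N,N,2-trimethylprop-1-en-1-amine, CH2Cl2) converts it into methyl 2-[(1S,2S,5S)-5-acetoxy-2-[(tert-butyldimethylsilyl)oxy]-1-(chlorocarbonyl)cyclohex-3-en-1-yl]acetate F4. In parallel 11 is stannylated (Me3SnSnMe3, Pd(PPh3)4, toluene, 80 °C) to (3E,6E)-2,6-dimethyl-7-(trimethylstannyl)hepta-3,6-dien-2-ol F5. Stille acylation of F4 with F5 (Pd2(dba)3, tri-2-furylphosphine, THF, 50 °C) gives the enone directly, so the route is rejoined at 14 without ever forming the free carbinol 13.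

Step 2, the mono-deacetylative silylation. Double cleavage of the diacetate or loss of the sensitive diene is possible. The fallback sets out from 3 and separates the two events. Mono-methanolysis (catalytic K2CO3, MeOH, 0 °C) releases a dienol that tautomerises to (2E)-4-oxobut-2-en-1-yl acetate F6; its remaining acetate is now an ordinary allylic ester and resists further cleavage. Soft enolisation (TBSOTf, Et3N, CH2Cl2, −78 → 0 °C) then removes the γ-proton and gives the silyl dienol ether, rejoining the route at 5. Any Z-isomer formed does not react in step 3.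

Further compounds
F1 | step 3 | methyl 2-[(1R,2R,5R)-5-acetoxy-2-[(tert-butyldimethylsilyl)oxy]-1-formylcyclohex-3-en-1-yl]acetate | CC(=O)O[C@H]1C=C[C@@H](O[Si](C)(C)C(C)(C)C)[C@](C=O)(CC(=O)OC)C1
F2 | step 3 | methyl 2-[(1S,2S,5S)-2-[(tert-butyldimethylsilyl)oxy]-1-formyl-5-hydroxycyclohex-3-en-1-yl]acetate | O[C@@H]1C=C[C@H](O[Si](C)(C)C(C)(C)C)[C@@](C=O)(CC(=O)OC)C1
F3 | step 6 | (1S,2S,5S)-5-acetoxy-2-[(tert-butyldimethylsilyl)oxy]-1-(2-methoxy-2-oxoethyl)cyclohex-3-ene-1-carboxylic acid | CC(=O)O[C@@H]1C=C[C@H](O[Si](C)(C)C(C)(C)C)[C@@](C(=O)O)(CC(=O)OC)C1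
F4 | step 6 | methyl 2-[(1S,2S,5S)-5-acetoxy-2-[(tert-butyldimethylsilyl)oxy]-1-(chlorocarbonyl)cyclohex-3-en-1-yl]acetate | CC(=O)O[C@@H]1C=C[C@H](O[Si](C)(C)C(C)(C)C)[C@@](C(=O)Cl)(CC(=O)OC)C1
F5 | step 6 | (3E,6E)-2,6-dimethyl-7-(trimethylstannyl)hepta-3,6-dien-2-ol | C[Sn](C)(C)/C=C(\C)C/C=C/C(C)(C)O
F6 | step 2 | (2E)-4-oxobut-2-en-1-yl acetate | CC(=O)OC/C=C/C=O
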